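Which of the four flasks holds the highest amount of Z at the end of its time?

| setting | Sunday's | Thursday's | Tuesday's | dusk | dawn | midnight | noon |
|---|---|---|---|---|---|---|---|
| J | 0.56 M | 0.56 M | 0.28 M | 0.56 M | 0.56 M | 0.56 M | 0.56 M |
| E | 1.6 M | 2.5 M | 1.12 M | 1.12 M | 1.12 M | 1.12 M | 1.12 M |
| temperature | 71 °C | 96 °C | 71 °C | 75 °C | 60 °C | 90 °C | 105 °C |
| remark | run made earlier | run made earlier | run made earlier |  |  |  |  |
| time |  |  |  | 1.0 h | 1.0 h | 1.0 h | 1.0 h |

| run | time / min | Z / % |
|---|---|---|
| Sunday's | 12.0 | 10.3 |
| Sunday's | 25.0 | 19.4 |
| Sunday's | 40.0 | 27.8 |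
| Sunday's | 50.0 | 31.0 |
| Thursday's | 1.33 | 11.3 |
| Thursday's | 3.00 | 22.0 |
| Thursday's | 8.00 | 38.4 |
| Thursday's | 20.0 | 41.6 |
| Tuesday's | 12.0 | 7.2 |
| Tuesday's | 25.0 | 14.3 |
| Tuesday's | 40.0 | 21.4 |
| Tuesday's | 50.0 | 25.6 |

(scatter of a reading: 0.3 percentage points)

1. the best flask by amount of Z, in percent of the J charged; "all alike" if 1.5 percentage points covers them all (dusk / dawn / midnight / noon / all alike)
2. amount of Z at the end, in percent of the J charged, dusk
3. amount of Z at the end, in percent of the J charged, dawn
4. amount of Z at the end, in percent of the J charged, midnight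
5. amount of Z at the end, in percent of the J charged, noon

- reactions considered so far: J + E -> Z + X; E + Z -> G + X; E + G -> L + X; E + L -> D + X; Z -> Q

1. Start with the order in E. Sunday's and Tuesday's first readings stand in the ratio 1.43, and their charges of E in the ratio 1.43. The two runs also differ in J, but the readings are in percent of the J charged, and a step first order in J gives the same percent from either charge. So I take the step J + E → Z + X, with constant kJ, as first order in J and in E, and I assume first order in Z and in E for E + Z → G + X, with constant kZ.

2. Now divide the loss rate of Z by the loss rate of J. Let j and z be the parts of the J charged present as J and as Z, and set Z → Q aside. E and time then cancel, leaving the selectivity factor s = kZ/kJ, a number that places z on a curve in j: z = (j^s − j)/(1 − s). The top of that curve lies at j = s·z.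

3. The forecast reads s from the curves as near 0.5 at Sunday's temperature and 0.7 at Thursday's, and I take over these readings. A straight line between them gives midnight the selectivity factor s = 0.652.

4. Compare midnight with its neighbour, Thursday's run. Thursday's has twice the E, but E cancels from s, so E does not move the curve. Thursday's is also hotter than midnight, and its s = 0.700 stands above midnight's. That puts Thursday's top at 43.5%, and its last reading is 41.6%. Midnight's top stands at 44.9%, reached at j = 29.3%, and this is higher than Thursday's.

5. Will midnight arrive there in time? The first readings, interpolated between Sunday's and Thursday's, give kJ of about 0.0218 /M/min. Reaching the top needs kJ times E times time to equal 1.23. The full charge would give 1.47, but E falls as it works, so I expect midnight to end close to its top.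

6. The forecast names midnight: dusk 33%, dawn 13.8%, midnight 44%, noon 32%. Its midnight figure lies below my top. It places midnight “near the maximum”.

7. The flasks give dusk 33.7%, dawn 13.8%, midnight 44.9% and noon 35.6%, so midnight leads.

    J + E → Z + X (k = 0.0250 /M/min, Ea = 79.0 kJ/mol)
    E + Z → G + X (k = 0.0160 /M/min, Ea = 99.0 kJ/mol)
    E + G → L + X (k = 0.0780 /M/min, Ea = 95.0 kJ/mol)
    E + L → D + X (k = 0.0570 /M/min, Ea = 83.0 kJ/mol)
    Z → Q (k = 1.00 × 10⁻⁴ /min, Ea = 116 kJ/mol)
    (constants at 90 °C)

At its end, midnight holds J 31.9% and Q 0.205%, so Z → Q stays small beside Z. Put that J into the curve with s = 0.652 and it returns 44.8%. Dusk has s = 0.532 and J 61.9%, so the curve returns 33.3%, where the dusk flask stands at 33.7%.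

The readings were computed on assumed constants; the scatter is artificial.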